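## The problem

The target is an isoflavone: a 5,7-dihydroxychromen-4-one (rings A and C) with a 2,4-dihydroxyphenyl ring B on C3, an (R)-2-hydroxy-3-methylbut-3-enyl chain on C6 and a prenyl group on C3'. The core skeleton is simple; the difficulty is regiochemistry, because ring A offers C6 and C8, ring B offers C3' and C5', and four phenols (7-OH, 4'-OH, 2'-OH and the chelated 5-OH) must be told apart. There is one stereocentre, the carbinol carbon of the C6 chain. Nothing else in the molecule is stereogenic, so it cannot be relayed from the substrate; it must be set by a chiral catalyst and then kept from ionising. The fragile parts are the two side chains: a prenyl group and an isopropenyl carbinol, each flanked by phenols, cyclise to chromans or dihydrofurans in strong acid, and neither survives BBr3, hydrogenolysis or an alkene-cleaving oxidant. Ring C opens at C2 under hard base, and the arylacetaldehyde needed on the way enolises easily. What makes a short core synthesis possible is the make-up of ring C: O1 is a phenol oxygen of ring A, C4 an acyl carbon, C3 the benzylic carbon of an arylacetic acid and C2 one extra carbon. Ring A has the oxygenation of threefold-symmetric phloroglucinol, so acylation at any ring carbon and closure through either neighbouring hydroxyl give the same chromone. A second feature settles the side chains: O5 has only C6 as a free ortho carbon (the other is C4a) and O2' has only C3' (the other is C1'), so a [3,3] shift from each oxygen has no regiochemical choice.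

## Retrosynthesis

**Target 22 from 21.** Only the C–O bonds of three methoxymethyl ethers (O5, O7, O4') are cut. Acetal protection is preferred to benzyl, silyl or acyl groups because it survives carbonate, hydride, 200 °C, osmium, chromium, fluoride and palladium and still leaves in dilute acid. Compound 21 already holds every carbon and the stereocentre. The forward step must free three phenols without touching either side chain.

**21 from 20, and 20 from 17 and 19.** The C3'–CH2 bond of the prenyl group is cut by a retro-Claisen step to the aryl 1,1-dimethylallyl ether 20, and the O2'–C bond of 20 is cut to phenol 17 and carbonate 19, itself one step from alcohol 18. Direct C-prenylation would give C3'/C5' mixtures, and a shift from O4' has two open ortho carbons; O2' has one. The prenyl group enters last because it would not survive the alkene cleavage that builds the ring A chain. Forward, O2' must be the only free phenol in 17.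

**17 from 16, and 16 from 14 and 15.** The silyl ether on O2' is removed (16), then the bond between the carbinol carbon and the isopropenyl carbon is cut, giving arylacetaldehyde 14 and 2-bromopropene 15. This cut creates the stereocentre in the bond-forming step itself. Routes through a C6 prenyl group (epoxidation and isomerisation, or dihydroxylation and dehydration) need more steps and a prenyl group that no [3,3] shift delivers to C6. Aldehyde 14 is achiral. The forward reaction must be non-basic and catalyst-controlled.

**14 from 12 (through diol 13), 12 from 11, 11 from 10.** The aldehyde is traced to the terminal alkene of 12, cleaved through diol 13. Compound 12 is phenol 11 with its 5-OH capped, and 11 comes from the 5-O-allyl ether 10 by cutting the C6–CH2 bond in a retro-Claisen step. The shift from O5 is preferred to electrophilic substitution of ring A, which does not distinguish C6 from C8 reliably. Forward, the allyl group must stop at C6, and the 5-OH must be capped before the aldehyde appears so that no lactol forms.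

**10 from 9, 9 from 8, 8 from 7, 7 from 6.** No skeletal bond is cut; the four phenols are sorted by reactivity. The chelated 5-OH takes the allyl group last (10 from 9), the crowded 2'-OH takes a bulky silyl group (9 from 8), the two most acidic phenols take acetals (8 from 7), and tetraol 7 comes from dimethyl ether 6 by demethylation. Demethylation is placed here because no later intermediate tolerates it. The forward sequence asks for one truly selective step, O7/O4' against O2'.

**6 from 1, 2 and 3 (through 4 and 5).** Three bonds around ring C are cut: C4–C4a back to phloroglucinol 1 and 2,4-dimethoxyphenylacetic acid 2, then C2–C3 and O1–C2 back to N,N-dimethylformamide 3 as the one-carbon unit. The intermediates are deoxybenzoin 4 and enaminoketone 5. Cutting C3–C1' or ring A instead would need prefunctionalised, regiodefined partners; this cut needs three commercial compounds and no regiocontrol on ring A. Ring B is carried as methyl ethers so that no 2'-hydroxyl can close a benzofuran. The forward reaction must stop at mono-acylation and formylate carbon, not oxygen.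

## Roads not taken

**Alternative 1:** The C3–C1' bond is cut, with O2' tied to an extra carboxyl carbon on C2. Forward, the aryl 3-bromochromone-2-carboxylate A2 would undergo intramolecular direct arylation with zerovalent palladium (oxidative addition at C3–Br, concerted metalation–deprotonation at C1'–H) to give the lactone-bridged isoflavone A1. The bridge carbon must then be excised by lactone opening and decarboxylation.
- Merits: the route is convergent, the tether forces arylation at the only ortho C–H of the ester oxygen, and ring B arrives with its prenyl group in place. O2' emerges uniquely marked as the lactone oxygen. That is better than the chosen plan, which spends steps 4 and 10 and accepts the selectivity risk of step 3 to tell O2' from O4'.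
- Weak points: ring A of A2 must be built as a regiodefined 6-substituted chromone acid, so the C6/C8 question that phloroglucinol symmetry erases returns at the start. The palladium step runs beside a prenyl and an isopropenyl group, both open to Heck-type insertion. Decarboxylation of a chromone-2-carboxylic acid normally needs copper and temperatures near 200 °C, which threatens both side chains, and hydroxide opening of the lactone also endangers ring C at C2.
- Comparison: the chosen plan sets against the O2' advantage a core made in one step from three commercial compounds and no step harsher than a 200 °C Claisen shift on a substrate without sensitive groups.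

**Alternative 2:** Ring A is cut instead of ring C, at C5–C6, C7–C8 and C4a–C5. Forward, irradiation of the 3-aryl-4-pyranone diazo ketone A4 triggers a Wolff rearrangement to a pyranonyl ketene. [2+2] addition of the chiral siloxyalkyne A5, four-electron ring opening, six-electron ring closure and tautomerisation give the 5-hydroxy-7-silyloxy isoflavone A3 with both side chains present.
- Merits: the C6 chain, its stereocentre and the 5-OH/7-O differentiation are fixed by construction, since the alkyne substituent must end between the new hydroxyl and the silyloxy group. Only deprotections follow. This is better than the chosen plan, which needs five steps (5 to 9) to bring the same chain onto C6.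
- Weak points: A4 and A5 are each multistep targets. A4 needs a pyranone acid already carrying the prenylated ring B and a diazo ketone synthesis; A5 needs the stereocentre made beforehand and an ester-to-ynol-ether homologation. The 4-pyranone chromophore is itself photolabile, and the ketene can be intercepted by the prenyl and isopropenyl alkenes.
- Comparison: the chosen plan answers with thermal bond formation throughout and a lower total count, at the price of a longer linear sequence on ring A.

**Alternative 3:** Ring C is cut at O1–C8a and C4–C4a. Forward, fluoride generates a ring A aryne from the silyl triflate A7. The enol oxygen of the formyl arylacetate A8 adds at C8a, and the aryl anion at C4a attacks the ester to give the fully protected target A6.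
- Merits: the conditions are mild, everything is in place before ring C closes, and one global deprotection remains. The regiochemistry is favourable, because a nucleophile adds to a 3-alkoxyaryne at the carbon remote from the ether, here C8a, leaving the anion at C4a where it is needed. In convergence and end-game length this road is better than the chosen plan.
- Weak points: A7 is a hexasubstituted benzene whose chain must sit between two ethers, so the C6/C8 problem is moved into a long precursor synthesis. The enol of A8 is ambident, and C-arylation or insertion of the aryne into the C–C bond of the formyl ester competes with O-arylation. The aryl anion can also be protonated by the acidic enol before it reaches the ester.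
- Comparison: the chosen plan sets against this a core step with no such chemoselectivity question and side chains placed by shifts that have one open position each.

Key step: step 1

Assumption: the chromium ligand of step 9 is an N-[2-(4-isopropyl-4,5-dihydrooxazol-2-yl)aryl]methanesulfonamide; its S enantiomer is taken to deliver the alkenyl group to the Si face of 14, and the R enantiomer is used instead, with no other change, if the carbinol proves to be S.

## Route

Step 1
Reactants: 1 phloroglucinol; 2 2,4-dimethoxyphenylacetic acid; 3 N,N-dimethylformamide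
Product: 6 5,7-dihydroxy-2',4'-dimethoxyisoflavone, via deoxybenzoin 4 (not isolated), via enaminoketone 5 (not isolated)
Conditions: BF3·OEt2 (neat), 85 °C; then 3, MsCl, 60 °C; H2O
Reagents that add atoms: none
Why: BF3·OEt2 activates acid 2 and promotes Friedel–Crafts C-acylation of 1 (directly or by O-acylation and Fries shift), giving deoxybenzoin 4 as its difluoroboron chelate and forming C4–C4a. The chloroiminium-type reagent from 3 and MsCl then formylates the methylene carbon, activated as a boron enolate, to give enaminoketone 5 and form C2–C3. An ortho hydroxyl of ring A adds to the β-carbon of 5 in a 6-endo-trig conjugate addition and dimethylamine is expelled, forming O1–C2 and closing ring C as the aromatic pyranone. The closest known reaction type is the one-pot deoxybenzoin and Vilsmeier-type isoflavone synthesis from phenols and arylacetic acids. No stereocentre is formed. The step needs mono-acylation, which the deactivating acyl group and its boron chelate secure; it needs no regiocontrol, because all three ring carbons and both flanking hydroxyls of 1 are equivalent; and it needs ring closure onto ring A only, which the methyl ethers of 2 secure by leaving no 2'-hydroxyl to form a benzofuran.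

Step 2
Reactants: 6 5,7-dihydroxy-2',4'-dimethoxyisoflavone
Product: 7 2',4',5,7-tetrahydroxyisoflavone
Conditions: BBr3 (6 equiv), CH2Cl2, −78 °C to rt; MeOH, H2O
Reagents that add atoms: none
Why: Lewis-acid demethylation of aryl methyl ethers (boron on oxygen, bromide attack at methyl); the chromone tolerates it, and it is placed here because no later intermediate would.

Step 3
Reactants: 7 2',4',5,7-tetrahydroxyisoflavone
Product: 8 2',5-dihydroxy-7,4'-bis(methoxymethoxy)isoflavone
Conditions: MOMCl (2.1 equiv), i-Pr2NEt, DMF, 0 °C
Reagents that add atoms: chloromethyl methyl ether, COCCl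
Why: Acidity- and hindrance-ranked O-alkylation: the 7-OH (a vinylogous acid) and the 4'-OH are the most acidic and most exposed, the 2'-OH is crowded by the twisted chromone and the 5-OH is chelated to C4=O, so two equivalents with a weak amine base should stop at the 7,4'-bis-ether.

Step 4
Reactants: 8 2',5-dihydroxy-7,4'-bis(methoxymethoxy)isoflavone
Product: 9 5-hydroxy-7,4'-bis(methoxymethoxy)-2'-(triisopropylsilyloxy)isoflavone
Conditions: TIPSCl, imidazole, DMF, 40 °C
Reagents that add atoms: chlorotriisopropylsilane, CC(C)[Si](Cl)(C(C)C)C(C)C
Why: Silylation of the only non-chelated phenol; the bulky silyl ether should resist carbonate, hydride base and 200 °C yet leave with fluoride beside acetals, and a silyl chloride with imidazole does not touch the chelated 5-OH.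

Step 5
Reactants: 9 5-hydroxy-7,4'-bis(methoxymethoxy)-2'-(triisopropylsilyloxy)isoflavone
Product: 10 5-allyloxy-7,4'-bis(methoxymethoxy)-2'-(triisopropylsilyloxy)isoflavone
Conditions: allyl bromide, K2CO3, DMF, 50 °C
Reagents that add atoms: allyl bromide, C=CCBr
Why: Williamson allylation of the last free phenol; warm carbonate in DMF is needed to break the hydrogen bond from the 5-OH to C4=O.

Step 6
Reactants: 10 5-allyloxy-7,4'-bis(methoxymethoxy)-2'-(triisopropylsilyloxy)isoflavone
Product: 11 6-allyl-5-hydroxy-7,4'-bis(methoxymethoxy)-2'-(triisopropylsilyloxy)isoflavone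
Conditions: PhNEt2, 200 °C
Reagents that add atoms: none
Why: Aromatic Claisen rearrangement: the [3,3] shift from O5 can only end on C6, because the other ortho carbon is the ring fusion C4a; rearomatisation restores the chelated 5-OH, and the small allyl group should not run on to C8.

Step 7
Reactants: 11 6-allyl-5-hydroxy-7,4'-bis(methoxymethoxy)-2'-(triisopropylsilyloxy)isoflavone
Product: 12 6-allyl-5,7,4'-tris(methoxymethoxy)-2'-(triisopropylsilyloxy)isoflavone
Conditions: NaH, MOMCl, DMF, 0 °C to rt
Reagents that add atoms: chloromethyl methyl ether, COCCl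
Why: O-Alkylation of the sodium phenoxide; capping the 5-OH prevents lactol and then benzofuran formation with the aldehyde of step 8.

Step 8
Reactants: 12 6-allyl-5,7,4'-tris(methoxymethoxy)-2'-(triisopropylsilyloxy)isoflavone
Product: 14 6-(2-oxoethyl)-5,7,4'-tris(methoxymethoxy)-2'-(triisopropylsilyloxy)isoflavone, via diol 13 (not isolated)
Conditions: OsO4 (2 mol%), NaIO4, 2,6-lutidine, dioxane–H2O, rt
Reagents that add atoms: sodium periodate (terminal oxidant, delivered through OsO4), [Na+].[O-]I(=O)(=O)=O
Why: Lemieux–Johnson cleavage: OsO4 dihydroxylates the only isolated alkene (the C2=C3 bond is a deactivated vinylogous ester) to diol 13 and periodate cleaves it; 2,6-lutidine suppresses over-oxidation, and the step comes before any prenyl group exists.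

Step 9
Reactants: 14 6-(2-oxoethyl)-5,7,4'-tris(methoxymethoxy)-2'-(triisopropylsilyloxy)isoflavone; 15 2-bromopropene
Product: 16 6-[(2R)-2-hydroxy-3-methylbut-3-enyl]-5,7,4'-tris(methoxymethoxy)-2'-(triisopropylsilyloxy)isoflavone
Conditions: CrCl2 (10 mol%), (S)-oxazoline sulfonamide ligand (11 mol%), 1,8-bis(dimethylamino)naphthalene (11 mol%), NiCl2(2,9-dimethyl-1,10-phenanthroline) (2 mol%), Mn, Zr(C5H5)2Cl2, LiCl, MeCN, rt
Reagents that add atoms: none
Why: Catalytic asymmetric Nozaki–Hiyama–Kishi alkenylation: zerovalent nickel inserts into the C–Br bond of 15 and the alkenyl group passes to ligand-bound chromium, which adds to the aldehyde under non-basic conditions that spare the enolisable aldehyde and the chromone. The chiral oxazoline sulfonamide on chromium selects the Si face of 14, which gives the R carbinol; the zirconocene dichloride frees the chromium alkoxide so that manganese can turn the cycle over.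

Step 10
Reactants: 16 6-[(2R)-2-hydroxy-3-methylbut-3-enyl]-5,7,4'-tris(methoxymethoxy)-2'-(triisopropylsilyloxy)isoflavone
Product: 17 2'-hydroxy-6-[(2R)-2-hydroxy-3-methylbut-3-enyl]-5,7,4'-tris(methoxymethoxy)isoflavone
Conditions: Bu4NF, AcOH, THF, 0 °C
Reagents that add atoms: none
Why: Fluoride cleaves the aryl O–Si bond at 0 °C because phenoxide is a good leaving group; acetals, chromone and carbinol are inert and AcOH buffers the phenoxide.

Step 11
Reactants: 18 2-methylbut-3-en-2-ol
Product: 19 tert-butyl 2-methylbut-3-en-2-yl carbonate
Conditions: n-BuLi, THF, −78 °C; Boc2O, −78 °C to rt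
Reagents that add atoms: di-tert-butyl dicarbonate, CC(C)(C)OC(=O)OC(=O)OC(C)(C)C
Why: Acylation of the lithium alkoxide of the tertiary allylic alcohol gives the mixed carbonate that serves as the ionisable C5 donor.

Step 12
Reactants: 17 2'-hydroxy-6-[(2R)-2-hydroxy-3-methylbut-3-enyl]-5,7,4'-tris(methoxymethoxy)isoflavone; 19 tert-butyl 2-methylbut-3-en-2-yl carbonate
Product: 20 6-[(2R)-2-hydroxy-3-methylbut-3-enyl]-5,7,4'-tris(methoxymethoxy)-2'-(2-methylbut-3-en-2-yloxy)isoflavone
Conditions: Pd(PPh3)4 (5 mol%), THF, 0 °C to rt
Reagents that add atoms: none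
Why: Decarboxylative Tsuji–Trost O-allylation: zerovalent palladium ionises 19 to a 1,1-dimethyl π-allyl complex, carbon dioxide and tert-butoxide; the tert-butoxide deprotonates the only phenol, and the phenoxide attacks the more substituted allyl terminus under kinetic control to give the branched ether. The far less acidic carbinol does not compete.

Step 13
Reactants: 20 6-[(2R)-2-hydroxy-3-methylbut-3-enyl]-5,7,4'-tris(methoxymethoxy)-2'-(2-methylbut-3-en-2-yloxy)isoflavone
Product: 21 2'-hydroxy-6-[(2R)-2-hydroxy-3-methylbut-3-enyl]-5,7,4'-tris(methoxymethoxy)-3'-(3-methylbut-2-enyl)isoflavone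
Conditions: PhMe, 120 °C (sealed tube)
Reagents that add atoms: none
Why: Aromatic Claisen rearrangement of a tertiary allyl aryl ether, which shifts near 120 °C: from O2' only C3' is an open ortho carbon (C1' carries ring C), and the allyl inversion of the [3,3] shift turns the 1,1-dimethylallyl group into the prenyl group. The stereocentre is remote and untouched.

Step 14
Reactants: 21 2'-hydroxy-6-[(2R)-2-hydroxy-3-methylbut-3-enyl]-5,7,4'-tris(methoxymethoxy)-3'-(3-methylbut-2-enyl)isoflavone
Product: 22 3-[2,4-dihydroxy-3-(3-methylbut-2-enyl)phenyl]-5,7-dihydroxy-6-[(2R)-2-hydroxy-3-methylbut-3-enyl]-4H-chromen-4-one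
Conditions: HCl (3 M aq), MeOH, 40 °C
Reagents that add atoms: none
Why: Acid-catalysed methanolysis of three aryl methoxymethyl acetals; dilute acid at 40 °C protonates acetal oxygen far faster than the trisubstituted or 1,1-disubstituted alkene, so both side chains and the R carbinol should survive.

## Compound list

1 | phloroglucinol | Oc1cc(O)cc(O)c1 | starting material
2 | 2,4-dimethoxyphenylacetic acid | COc1ccc(CC(=O)O)c(OC)c1 | starting material
3 | N,N-dimethylformamide | CN(C)C=O | starting material
4 | 2-(2,4-dimethoxyphenyl)-1-(2,4,6-trihydroxyphenyl)ethanone (deoxybenzoin) | COc1ccc(CC(=O)c2c(O)cc(O)cc2O)c(OC)c1 | intermediate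
5 | 3-(dimethylamino)-2-(2,4-dimethoxyphenyl)-1-(2,4,6-trihydroxyphenyl)prop-2-en-1-one (enaminoketone) | CN(C)C=C(C(=O)c1c(O)cc(O)cc1O)c1ccc(OC)cc1OC | intermediate
6 | 5,7-dihydroxy-2',4'-dimethoxyisoflavone | COc1ccc(-c2coc3cc(O)cc(O)c3c2=O)c(OC)c1 | intermediate
7 | 2',4',5,7-tetrahydroxyisoflavone | Oc1ccc(-c2coc3cc(O)cc(O)c3c2=O)c(O)c1 | intermediate
8 | 2',5-dihydroxy-7,4'-bis(methoxymethoxy)isoflavone | COCOc1ccc(-c2coc3cc(OCOC)cc(O)c3c2=O)c(O)c1 | intermediate
9 | 5-hydroxy-7,4'-bis(methoxymethoxy)-2'-(triisopropylsilyloxy)isoflavone | COCOc1ccc(-c2coc3cc(OCOC)cc(O)c3c2=O)c(O[Si](C(C)C)(C(C)C)C(C)C)c1 | intermediate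
10 | 5-allyloxy-7,4'-bis(methoxymethoxy)-2'-(triisopropylsilyloxy)isoflavone | C=CCOc1cc(OCOC)cc2occ(-c3ccc(OCOC)cc3O[Si](C(C)C)(C(C)C)C(C)C)c(=O)c12 | intermediate
11 | 6-allyl-5-hydroxy-7,4'-bis(methoxymethoxy)-2'-(triisopropylsilyloxy)isoflavone | C=CCc1c(OCOC)cc2occ(-c3ccc(OCOC)cc3O[Si](C(C)C)(C(C)C)C(C)C)c(=O)c2c1O | intermediate
12 | 6-allyl-5,7,4'-tris(methoxymethoxy)-2'-(triisopropylsilyloxy)isoflavone | C=CCc1c(OCOC)cc2occ(-c3ccc(OCOC)cc3O[Si](C(C)C)(C(C)C)C(C)C)c(=O)c2c1OCOC | intermediate
13 | 6-(2,3-dihydroxypropyl)-5,7,4'-tris(methoxymethoxy)-2'-(triisopropylsilyloxy)isoflavone (both carbinol epimers) | OCC(O)Cc1c(OCOC)cc2occ(-c3ccc(OCOC)cc3O[Si](C(C)C)(C(C)C)C(C)C)c(=O)c2c1OCOC | intermediate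
14 | 6-(2-oxoethyl)-5,7,4'-tris(methoxymethoxy)-2'-(triisopropylsilyloxy)isoflavone | O=CCc1c(OCOC)cc2occ(-c3ccc(OCOC)cc3O[Si](C(C)C)(C(C)C)C(C)C)c(=O)c2c1OCOC | intermediate
15 | 2-bromopropene | C=C(C)Br | starting material
16 | 6-[(2R)-2-hydroxy-3-methylbut-3-enyl]-5,7,4'-tris(methoxymethoxy)-2'-(triisopropylsilyloxy)isoflavone | C=C(C)[C@H](O)Cc1c(OCOC)cc2occ(-c3ccc(OCOC)cc3O[Si](C(C)C)(C(C)C)C(C)C)c(=O)c2c1OCOC | intermediate
17 | 2'-hydroxy-6-[(2R)-2-hydroxy-3-methylbut-3-enyl]-5,7,4'-tris(methoxymethoxy)isoflavone | C=C(C)[C@H](O)Cc1c(OCOC)cc2occ(-c3ccc(OCOC)cc3O)c(=O)c2c1OCOC | intermediate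
18 | 2-methylbut-3-en-2-ol | C=CC(C)(C)O | starting material
19 | tert-butyl 2-methylbut-3-en-2-yl carbonate | C=CC(C)(C)OC(=O)OC(C)(C)C | intermediate
20 | 6-[(2R)-2-hydroxy-3-methylbut-3-enyl]-5,7,4'-tris(methoxymethoxy)-2'-(2-methylbut-3-en-2-yloxy)isoflavone | C=C(C)[C@H](O)Cc1c(OCOC)cc2occ(-c3ccc(OCOC)cc3OC(C)(C)C=C)c(=O)c2c1OCOC | intermediate
21 | 2'-hydroxy-6-[(2R)-2-hydroxy-3-methylbut-3-enyl]-5,7,4'-tris(methoxymethoxy)-3'-(3-methylbut-2-enyl)isoflavone | C=C(C)[C@H](O)Cc1c(OCOC)cc2occ(-c3ccc(OCOC)c(CC=C(C)C)c3O)c(=O)c2c1OCOC | intermediate
22 | 3-[2,4-dihydroxy-3-(3-methylbut-2-enyl)phenyl]-5,7-dihydroxy-6-[(2R)-2-hydroxy-3-methylbut-3-enyl]-4H-chromen-4-one | C=C(C)[C@H](O)Cc1c(O)cc2occ(-c3ccc(O)c(CC=C(C)C)c3O)c(=O)c2c1O | target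

## Step count and least certain steps

Total: 14 steps. Longest linear sequence: 13 steps (steps 1 to 10 and 12 to 14, from 1, 2 and 3 to 22); step 11 is a one-step side branch.

**Step 1 (key step).** The most likely failure is over-reaction of the chloroiminium reagent with the electron-rich rings (C-formylation of ring A or of the dimethoxyphenyl ring) or incomplete C-acylation, because acylation and formylation share one pot and neither intermediate is purified. Fallback: the same three bonds are made in stages. Setting out from 1, a Houben–Hoesch condensation with commercial 2,4-dimethoxyphenylacetonitrile (ZnCl2, HCl gas, Et2O, 0 °C) gives 2-(2,4-dimethoxyphenyl)-1-(2,4,6-trihydroxyphenyl)ethaniminium chloride F1. Hot water hydrolyses it to deoxybenzoin 4, now isolated and purified. N,N-Dimethylformamide dimethyl acetal in THF at 60 °C then gives enaminoketone 5, which closes on acidification to 6, where the route is rejoined.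

**Step 3.** The most likely failure is insufficient discrimination between the 4'- and 2'-hydroxyls, giving mis- or over-alkylation, because their acidities differ little and a small electrophile feels little of the crowding at O2'. Fallback: steric discrimination with a bulky silyl chloride, then a group swap. Setting out from 7, TBSCl (2.1 equiv) and imidazole at 0 °C give 5,2'-dihydroxy-7,4'-bis(tert-butyldimethylsilyloxy)isoflavone F2. TIPSOTf and 2,6-lutidine give 5-hydroxy-7,4'-bis(tert-butyldimethylsilyloxy)-2'-(triisopropylsilyloxy)isoflavone F3. K2CO3 in MeOH at 0 °C removes the two exposed tert-butyldimethylsilyl groups but not the hindered triisopropylsilyl group, giving 5,7,4'-trihydroxy-2'-(triisopropylsilyloxy)isoflavone F4. MOMCl (2 equiv) and i-Pr2NEt then protect O7 and O4', leaving only the chelated 5-OH, and the route is rejoined at 9.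

**Step 9.** The most likely failure is poor facial selectivity, because the aldehyde is unbranched at its α-carbon and the neighbouring acetal oxygens can chelate chromium; self-condensation of the enolisable aldehyde before addition is the second concern. Fallback: set the stereocentre by reduction instead of addition. Setting out from 14, an achiral Nozaki–Hiyama–Kishi addition of 15 (CrCl2, NiCl2 cat., DMF) gives racemic 6-(2-hydroxy-3-methylbut-3-enyl)-5,7,4'-tris(methoxymethoxy)-2'-(triisopropylsilyloxy)isoflavone F5. Dess–Martin oxidation gives 6-(3-methyl-2-oxobut-3-enyl)-5,7,4'-tris(methoxymethoxy)-2'-(triisopropylsilyloxy)isoflavone F6. Corey–Bakshi–Shibata reduction with (S)-1-methyl-3,3-diphenyltetrahydro-1H,3H-pyrrolo[1,2-c][1,3,2]oxazaborole and catecholborane at −78 °C, in which the isopropenyl group acts as the larger substituent, should give the R carbinol and rejoin the route at 16.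

**Step 12.** The most likely failure is loss of the branched selectivity by ionisation and recombination to the linear prenyl ether, or a sluggish reaction of the crowded 2'-phenol; the linear ether would give the wrong C-isomer in step 13. Fallback: build the tertiary ether from an alkyne, where no linear isomer exists. Setting out from 17, 3-chloro-3-methylbut-1-yne with CuCl2 (cat.) and DBU in MeCN at 0 °C gives 6-[(2R)-2-hydroxy-3-methylbut-3-enyl]-5,7,4'-tris(methoxymethoxy)-2'-(2-methylbut-3-yn-2-yloxy)isoflavone F7. Semihydrogenation over Pd/CaCO3–Pb(OAc)2 with quinoline reduces the terminal alkyne faster than the 1,1-disubstituted alkene and rejoins the route at 20.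

**Step 14.** The most likely failure is acid-promoted cyclisation of the prenyl or isopropenyl carbinol chain onto a neighbouring phenol, or ionisation of the allylic alcohol with loss of configuration, because the last acetals to leave need the longest exposure. Fallback: aprotic silyl-transfer unmasking. Setting out from 21, TMSOTf and 2,2'-bipyridyl in CH2Cl2 at 0 °C exchange the three aryl acetals for silyl groups and silylate the two free hydroxyls, giving the pentakis(trimethylsilyl) ether F8. Water on work-up hydrolyses all five silyl ethers to 22.

## Further compounds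

F1 | step 1 | 2-(2,4-dimethoxyphenyl)-1-(2,4,6-trihydroxyphenyl)ethaniminium chloride | COc1ccc(CC(=[NH2+])c2c(O)cc(O)cc2O)c(OC)c1.[Cl-]
F2 | step 3 | 5,2'-dihydroxy-7,4'-bis(tert-butyldimethylsilyloxy)isoflavone | CC(C)(C)[Si](C)(C)Oc1ccc(-c2coc3cc(O[Si](C)(C)C(C)(C)C)cc(O)c3c2=O)c(O)c1
F3 | step 3 | 5-hydroxy-7,4'-bis(tert-butyldimethylsilyloxy)-2'-(triisopropylsilyloxy)isoflavone | CC(C)(C)[Si](C)(C)Oc1ccc(-c2coc3cc(O[Si](C)(C)C(C)(C)C)cc(O)c3c2=O)c(O[Si](C(C)C)(C(C)C)C(C)C)c1
F4 | step 3 | 5,7,4'-trihydroxy-2'-(triisopropylsilyloxy)isoflavone | Oc1ccc(-c2coc3cc(O)cc(O)c3c2=O)c(O[Si](C(C)C)(C(C)C)C(C)C)c1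
F5 | step 9 | racemic 6-(2-hydroxy-3-methylbut-3-enyl)-5,7,4'-tris(methoxymethoxy)-2'-(triisopropylsilyloxy)isoflavone | C=C(C)C(O)Cc1c(OCOC)cc2occ(-c3ccc(OCOC)cc3O[Si](C(C)C)(C(C)C)C(C)C)c(=O)c2c1OCOC
F6 | step 9 | 6-(3-methyl-2-oxobut-3-enyl)-5,7,4'-tris(methoxymethoxy)-2'-(triisopropylsilyloxy)isoflavone | C=C(C)C(=O)Cc1c(OCOC)cc2occ(-c3ccc(OCOC)cc3O[Si](C(C)C)(C(C)C)C(C)C)c(=O)c2c1OCOC
F7 | step 12 | 6-[(2R)-2-hydroxy-3-methylbut-3-enyl]-5,7,4'-tris(methoxymethoxy)-2'-(2-methylbut-3-yn-2-yloxy)isoflavone | C=C(C)[C@H](O)Cc1c(OCOC)cc2occ(-c3ccc(OCOC)cc3OC(C)(C)C#C)c(=O)c2c1OCOC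
F8 | step 14 | pentakis(trimethylsilyl) ether of 22 (O5, O7, O2', O4' and the R carbinol oxygen) | C=C(C)[C@H](O[Si](C)(C)C)Cc1c(O[Si](C)(C)C)cc2occ(-c3ccc(O[Si](C)(C)C)c(CC=C(C)C)c3O[Si](C)(C)C)c(=O)c2c1O[Si](C)(C)C
A1 | alternative 1 | lactone-bridged isoflavone (ester between O2' and a carboxyl on C2), tris(methoxymethyl) ether and silyl ether, both side chains present | C=C(C)[C@H](O[Si](C)(C)C(C)(C)C)Cc1c(OCOC)cc2oc3c(-c4ccc(OCOC)c(CC=C(C)C)c4OC3=O)c(=O)c2c1OCOC
A2 | alternative 1 | 3-(methoxymethoxy)-2-(3-methylbut-2-enyl)phenyl 3-bromo-6-[(2R)-2-(tert-butyldimethylsilyloxy)-3-methylbut-3-enyl]-5,7-bis(methoxymethoxy)-4-oxo-4H-chromene-2-carboxylate | C=C(C)[C@H](O[Si](C)(C)C(C)(C)C)Cc1c(OCOC)cc2oc(C(=O)Oc3cccc(OCOC)c3CC=C(C)C)c(Br)c(=O)c2c1OCOC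
A3 | alternative 2 | 5-hydroxy-7-(triisopropylsilyloxy)isoflavone with the silylated (R)-chain on C6 and ring B as prenylated bis(methoxymethyl) ether | C=C(C)[C@H](O[Si](C)(C)C(C)(C)C)Cc1c(O[Si](C(C)C)(C(C)C)C(C)C)cc2occ(-c3ccc(OCOC)c(CC=C(C)C)c3OCOC)c(=O)c2c1O
A4 | alternative 2 | 2-(diazoacetyl)-5-[2,4-bis(methoxymethoxy)-3-(3-methylbut-2-enyl)phenyl]-4H-pyran-4-one | [N-]=[N+]=CC(=O)c1cc(=O)c(-c2ccc(OCOC)c(CC=C(C)C)c2OCOC)co1
A5 | alternative 2 | (3R)-3-(tert-butyldimethylsilyloxy)-2-methyl-6-(triisopropylsilyloxy)hex-1-en-5-yne | C=C(C)[C@H](O[Si](C)(C)C(C)(C)C)CC#CO[Si](C(C)C)(C(C)C)C(C)C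
A6 | alternative 3 | fully protected target (four methoxymethyl ethers, tert-butyldimethylsilyl ether on the R carbinol) | C=C(C)[C@H](O[Si](C)(C)C(C)(C)C)Cc1c(OCOC)cc2occ(-c3ccc(OCOC)c(CC=C(C)C)c3OCOC)c(=O)c2c1OCOC
A7 | alternative 3 | 4-[(2R)-2-(tert-butyldimethylsilyloxy)-3-methylbut-3-enyl]-3,5-bis(methoxymethoxy)-2-(trimethylsilyl)phenyl trifluoromethanesulfonate | C=C(C)[C@H](O[Si](C)(C)C(C)(C)C)Cc1c(OCOC)cc(OS(=O)(=O)C(F)(F)F)c([Si](C)(C)C)c1OCOC
A8 | alternative 3 | methyl 2-[2,4-bis(methoxymethoxy)-3-(3-methylbut-2-enyl)phenyl]-3-hydroxyacrylate | COC(=O)C(=CO)c1ccc(OCOC)c(CC=C(C)C)c1OCOC
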